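**Retrosynthetic overview**

1. Coumarin A and coumarin B end in the same pyran-2-one ring (O1–C2(=O)–C3=C4, fused at C4a/C8a, with C4a ortho to the ring oxygen and para to the 7-OMe). O1–C2 and C3=C4 of both rings are therefore cut together, which gives bis-salicylaldehyde 21 and two molecules of Ph3P=CHCO2Et (22).
2. The two CHO groups of 21 come from double ortho-formylation of bisphenol 19. The (E)-styryl bond of 19 comes from a Horner–Wadsworth–Emmons union of ring-C aldehyde 11 with benzylphosphonate 16.
3. Aldehyde 11 comes from 9 by enolate C-methylation anti to the aryl group. The methyl is added on the ring because an α,α-dialkyl enamine with two similar branches would not fix C6'. Aldehyde 9 comes from 8 by ring-closing metathesis, and 8 from aryl vinyl carbinol 3 and 5-methylhex-5-enal (7) by Ir/enamine allylation, which sets C1'.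
4. Ring order: ring C first (step 6), then both pyranone rings of coumarins A and B together (step 15). Ring C is numbered C1' (bears coumarin A) to C6' (bears CH3 and the styryl group); aryl and styryl are cis, (1'S,6'S).

Key step: step 15

Assumption: in step 5 the (R)-configured (P,olefin) ligand is taken to give the (3S) benzylic centre of 8 and the (R)-amine the (2S) centre; the sense of induction would be checked on the first run and the mirror-image ligand used if it were reversed.

**Route**

Step 1
Reactants: 1 4-hydroxy-2-methoxybenzaldehyde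
Product: 2 2-methoxy-4-(methoxymethoxy)benzaldehyde
Conditions: MOMCl, i-Pr2NEt, CH2Cl2, 0 °C → rt
Reagents that add atoms: chloromethyl methyl ether, COCCl
Why: O-alkylation of the acidic para-formyl phenol with the α-chloro ether (Williamson-type) should give the MOM acetal, which withstands the Grignard, enolate and phosphonate-anion steps ahead.

Step 2
Reactants: 2 2-methoxy-4-(methoxymethoxy)benzaldehyde
Product: 3 rac-1-[2-methoxy-4-(methoxymethoxy)phenyl]prop-2-en-1-ol
Conditions: CH2=CHMgBr, THF, −78 → 0 °C; sat. aq. NH4Cl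
Reagents that add atoms: vinylmagnesium bromide, C=C[Mg]Br
Why: Grignard 1,2-addition to the aryl aldehyde gives the branched allylic alcohol; the racemate suffices because step 5 is enantioconvergent.

Step 3
Reactants: 4 4-bromo-2-methylbut-1-ene
Product: 6 5-methylhex-5-en-1-ol, via (3-methylbut-3-en-1-yl)magnesium bromide 5 (not isolated)
Conditions: Mg, THF, rt; then ethylene oxide, CuI (cat.), −30 → 0 °C; sat. aq. NH4Cl
Reagents that add atoms: oxirane, C1CO1
Why: Grignard formation followed by copper-assisted SN2 opening of the epoxide is a standard two-carbon homologation of a primary bromide.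

Step 4
Reactants: 6 5-methylhex-5-en-1-ol
Product: 7 5-methylhex-5-enal
Conditions: TEMPO (cat.), PhI(OAc)2, CH2Cl2, rt
Reagents that add atoms: none
Why: The oxoammonium (TEMPO) oxidation of a primary alcohol stops at the aldehyde and leaves the 1,1-disubstituted alkene alone.

Step 5
Reactants: 3 rac-1-[2-methoxy-4-(methoxymethoxy)phenyl]prop-2-en-1-ol; 7 5-methylhex-5-enal
Product: 8 (2S,3S)-3-[2-methoxy-4-(methoxymethoxy)phenyl]-2-(3-methylbut-3-en-1-yl)pent-4-enal
Conditions: [Ir(cod)Cl]2 (3 mol%), (R)-BINOL-derived phosphoramidite with N-dibenzo[b,f]azepinyl group ((P,olefin) ligand, 12 mol%), (R)-α,α-bis[3,5-bis(trifluoromethyl)phenyl]prolinol TMS ether (15 mol%), (MeO)2P(O)OH (5 mol%), ClCH2CH2Cl, 25 °C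
Reagents that add atoms: none
Why: Dual iridium/enamine catalysis (enantioconvergent Ir-catalysed allylic substitution): racemic 3 ionises to an (η3-allyl)iridium complex whose (P,olefin) ligand directs the enamine of 7 to the aryl-bearing terminus and to one allyl face, which sets C3 (the future C1'), while the prolinol ether sets C2, a centre that is planarised again in step 7 so that only the ligand-controlled centre has to be right.

Step 6
Reactants: 8 (2S,3S)-3-[2-methoxy-4-(methoxymethoxy)phenyl]-2-(3-methylbut-3-en-1-yl)pent-4-enal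
Product: 9 (1S,2S)-2-[2-methoxy-4-(methoxymethoxy)phenyl]-4-methylcyclohex-3-ene-1-carbaldehyde
Conditions: second-generation Grubbs catalyst, RuCl2(=CHPh)(H2IMes)(PCy3) (5 mol%), CH2Cl2, 40 °C
Reagents that add atoms: none
Why: Ring-closing metathesis between the vinyl group and the 1,1-disubstituted alkene should close ring C as a six-membered ring with the trisubstituted C2'=C3' alkene and release ethene, without touching a stereocentre.

Step 7
Reactants: 9 (1S,2S)-2-[2-methoxy-4-(methoxymethoxy)phenyl]-4-methylcyclohex-3-ene-1-carbaldehyde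
Product: 11 (1R,2R)-2-[2-methoxy-4-(methoxymethoxy)phenyl]-1,4-dimethylcyclohex-3-ene-1-carbaldehyde, via potassium enolate 10 (not isolated)
Conditions: KOtBu, MeI, THF, −20 → 0 °C
Reagents that add atoms: iodomethane, CI
Why: Enolate C-alkylation of an α-branched aldehyde: both C1 epimers of 9 converge on the exocyclic enolate 10, in which the C2 aryl group sits pseudoaxial to escape allylic strain and shields one face, so iodomethane should bond to C1 from the opposite face and place CH3 trans and CHO cis to the aryl group, which is the C1'/C6' relationship of the target.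

Step 8
Reactants: 12 2-hydroxy-6-methoxybenzaldehyde
Product: 13 2-methoxy-6-(methoxymethoxy)benzaldehyde
Conditions: MOMCl, i-Pr2NEt, CH2Cl2, 0 → 40 °C
Reagents that add atoms: chloromethyl methyl ether, COCCl
Why: O-alkylation of the salicylaldehyde phenol with the α-chloro ether (Williamson-type) masks the hydroxyl before the benzylic carbanion is made.

Step 9
Reactants: 13 2-methoxy-6-(methoxymethoxy)benzaldehyde
Product: 14 [2-methoxy-6-(methoxymethoxy)phenyl]methanol
Conditions: NaBH4, MeOH, 0 °C
Reagents that add atoms: none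
Why: Borohydride reduction of an aryl aldehyde to the benzyl alcohol is selective and leaves both acetal and ether untouched.

Step 10
Reactants: 14 [2-methoxy-6-(methoxymethoxy)phenyl]methanol
Product: 15 2-(bromomethyl)-1-methoxy-3-(methoxymethoxy)benzene
Conditions: CBr4, PPh3, CH2Cl2, 0 °C; used at once
Reagents that add atoms: carbon tetrabromide, BrC(Br)(Br)Br
Why: The Appel bromination runs under neutral conditions, so no HBr is present that could cleave the MOM group of this electron-rich benzyl system.

Step 11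
Reactants: 15 2-(bromomethyl)-1-methoxy-3-(methoxymethoxy)benzene
Product: 16 diethyl {[2-methoxy-6-(methoxymethoxy)phenyl]methyl}phosphonate
Conditions: P(OEt)3 (neat), 110 °C
Reagents that add atoms: triethyl phosphite, CCOP(OCC)OCC
Why: Michaelis–Arbuzov reaction of a reactive benzylic bromide with triethyl phosphite, with loss of bromoethane.

Step 12
Reactants: 11 (1R,2R)-2-[2-methoxy-4-(methoxymethoxy)phenyl]-1,4-dimethylcyclohex-3-ene-1-carbaldehyde; 16 diethyl {[2-methoxy-6-(methoxymethoxy)phenyl]methyl}phosphonate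
Product: 18 1-methoxy-2-[(E)-2-{(1S,2S)-2-[2-methoxy-4-(methoxymethoxy)phenyl]-1,4-dimethylcyclohex-3-en-1-yl}ethenyl]-3-(methoxymethoxy)benzene, via sodium phosphonate carbanion 17 (not isolated)
Conditions: 16, NaH, 15-crown-5, THF, 0 °C; then 11, 0 → 50 °C
Reagents that add atoms: none
Why: Horner–Wadsworth–Emmons olefination: carbanion 17 adds reversibly to the non-enolisable neopentyl aldehyde and the adduct collapses through the anti oxaphosphetane with loss of diethyl phosphate, which should give the (E)-styryl bond while the quaternary centre and the remote benzylic C–H stay untouched.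

Step 13
Reactants: 18 1-methoxy-2-[(E)-2-{(1S,2S)-2-[2-methoxy-4-(methoxymethoxy)phenyl]-1,4-dimethylcyclohex-3-en-1-yl}ethenyl]-3-(methoxymethoxy)benzene
Product: 19 2-[(E)-2-{(1S,2S)-2-(4-hydroxy-2-methoxyphenyl)-1,4-dimethylcyclohex-3-en-1-yl}ethenyl]-3-methoxyphenol
Conditions: p-TsOH·H2O (cat.), MeOH, 25–40 °C
Reagents that add atoms: none
Why: Acid-catalysed transacetalisation to methanol frees both phenols as dimethoxymethane under conditions mild enough to leave the aryl methyl ethers, the trisubstituted ring alkene and the electron-rich styrene unchanged.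

Step 14
Reactants: 19 2-[(E)-2-{(1S,2S)-2-(4-hydroxy-2-methoxyphenyl)-1,4-dimethylcyclohex-3-en-1-yl}ethenyl]-3-methoxyphenol
Product: 21 5-{(1S,6S)-6-[(E)-2-(3-formyl-2-hydroxy-6-methoxyphenyl)ethenyl]-3,6-dimethylcyclohex-2-en-1-yl}-2-hydroxy-4-methoxybenzaldehyde, via bis(hydroxymethyl) bisphenol 20 (not isolated)
Conditions: MgCl2, Et3N, (CH2O)n, MeCN, 80 °C; then 1 M HCl
Reagents that add atoms: paraformaldehyde (as formaldehyde), C=O
Why: Magnesium-mediated ortho-formylation (Casnati–Skattebøl): each magnesium phenoxide delivers formaldehyde to an ortho carbon and a second formaldehyde oxidises the hydroxymethyl group by hydride transfer; ring B has a single free ortho site, and in ring A the site para to OCH3 is favoured over the one wedged between OH and OCH3.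

Step 15
Reactants: 21 5-{(1S,6S)-6-[(E)-2-(3-formyl-2-hydroxy-6-methoxyphenyl)ethenyl]-3,6-dimethylcyclohex-2-en-1-yl}-2-hydroxy-4-methoxybenzaldehyde; 22 ethyl (triphenylphosphoranylidene)acetate (2.5 equiv)
Product: 24 7-methoxy-6-{(1S,6S)-6-[(E)-2-(7-methoxy-2-oxo-2H-chromen-8-yl)ethenyl]-3,6-dimethylcyclohex-2-en-1-yl}-2H-chromen-2-one (target), via bis-(E)-cinnamate 23 (not isolated)
Conditions: 22, toluene–MeOH, 25 → 50 °C; then n-Bu3P (0.4 equiv), 70 °C, argon
Reagents that add atoms: none
Why: Each aldehyde of 21 undergoes Wittig olefination with the stabilised ylide 22 (oxaphosphetane, loss of Ph3P=O) to give the bis-(E)-o-hydroxycinnamate 23, which puts C3=C4 of coumarin A and of coumarin B in place. n-Bu3P then adds reversibly to each cinnamate β-carbon, so that C3–C4 becomes a rotating single bond and the neighbouring phenol can reach the ester carbonyl; acyl substitution with loss of ethanol (6-exo-trig lactonisation, once for each pyranone ring) forms O1–C2, and E1cB loss of n-Bu3P restores C3=C4, now cis within the ring. The closest known reactions are the coumarin synthesis from salicylaldehydes and Ph3P=CHCO2R and the phosphine-catalysed cyclisation of (E)-o-hydroxycinnamates at 60–70 °C. No stereocentre is formed, and C1' and C6' of ring C are not touched. The step needs chemoselectivity and thermal mildness: the ring-C alkene and the styryl alkene are not Michael acceptors and should stay inert to ylide and phosphine, and working at 70 °C instead of forcing a thermal E/Z equilibration near 200 °C spares the C1'–C6' bond, which is the benzylic, doubly allylic 3,4-bond of a 1,5-diene and could undergo a [3,3] shift or homolytic stereomutation on hard heating. The regiochemistry of both annulations is fixed beforehand by the positions of the two CHO groups in 21.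

**Compound list**

1 | 4-hydroxy-2-methoxybenzaldehyde | O=Cc1ccc(O)cc1OC | starting material
2 | 2-methoxy-4-(methoxymethoxy)benzaldehyde | COCOc1ccc(C=O)c(OC)c1 | intermediate
3 | rac-1-[2-methoxy-4-(methoxymethoxy)phenyl]prop-2-en-1-ol | C=CC(O)c1ccc(OCOC)cc1OC | intermediate
4 | 4-bromo-2-methylbut-1-ene | C=C(C)CCBr | starting material
5 | (3-methylbut-3-en-1-yl)magnesium bromide (not isolated) | C=C(C)CC[Mg]Br | intermediate
6 | 5-methylhex-5-en-1-ol | C=C(C)CCCCO | intermediate
7 | 5-methylhex-5-enal | C=C(C)CCCC=O | intermediate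
8 | (2S,3S)-3-[2-methoxy-4-(methoxymethoxy)phenyl]-2-(3-methylbut-3-en-1-yl)pent-4-enal | COc1cc(OCOC)ccc1[C@H]([C@@H](C=O)CCC(C)=C)C=C | intermediate
9 | (1S,2S)-2-[2-methoxy-4-(methoxymethoxy)phenyl]-4-methylcyclohex-3-ene-1-carbaldehyde (trans) | COc1cc(OCOC)ccc1[C@H]1C=C(C)CC[C@@H]1C=O | intermediate
10 | potassium enolate of 9 (C1 planar, C2 unchanged; not isolated) | COc1cc(OCOC)ccc1[C@H]1C=C(C)CCC1=C[O-].[K+] | intermediate
11 | (1R,2R)-2-[2-methoxy-4-(methoxymethoxy)phenyl]-1,4-dimethylcyclohex-3-ene-1-carbaldehyde (CHO cis to aryl) | COc1cc(OCOC)ccc1[C@H]1C=C(C)CC[C@@]1(C)C=O | intermediate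
12 | 2-hydroxy-6-methoxybenzaldehyde | COc1cccc(O)c1C=O | starting material
13 | 2-methoxy-6-(methoxymethoxy)benzaldehyde | COCOc1cccc(OC)c1C=O | intermediate
14 | [2-methoxy-6-(methoxymethoxy)phenyl]methanol | COCOc1cccc(OC)c1CO | intermediate
15 | 2-(bromomethyl)-1-methoxy-3-(methoxymethoxy)benzene | COCOc1cccc(OC)c1CBr | intermediate
16 | diethyl {[2-methoxy-6-(methoxymethoxy)phenyl]methyl}phosphonate | CCOP(=O)(Cc1c(OC)cccc1OCOC)OCC | intermediate
17 | sodium carbanion of 16 (not isolated) | CCOP(=O)([CH-]c1c(OC)cccc1OCOC)OCC.[Na+] | intermediate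
18 | 1-methoxy-2-[(E)-2-{(1S,2S)-2-[2-methoxy-4-(methoxymethoxy)phenyl]-1,4-dimethylcyclohex-3-en-1-yl}ethenyl]-3-(methoxymethoxy)benzene | COc1cc(OCOC)ccc1[C@H]1C=C(C)CC[C@@]1(C)/C=C/c1c(OC)cccc1OCOC | intermediate
19 | 2-[(E)-2-{(1S,2S)-2-(4-hydroxy-2-methoxyphenyl)-1,4-dimethylcyclohex-3-en-1-yl}ethenyl]-3-methoxyphenol | COc1cc(O)ccc1[C@H]1C=C(C)CC[C@@]1(C)/C=C/c1c(OC)cccc1O | intermediate
20 | bis(hydroxymethyl) analogue of 21 (each CHO replaced by CH2OH; present as magnesium phenoxide, not isolated) | COc1cc(O)c(CO)cc1[C@H]1C=C(C)CC[C@@]1(C)/C=C/c1c(OC)ccc(CO)c1O | intermediate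
21 | 5-{(1S,6S)-6-[(E)-2-(3-formyl-2-hydroxy-6-methoxyphenyl)ethenyl]-3,6-dimethylcyclohex-2-en-1-yl}-2-hydroxy-4-methoxybenzaldehyde | COc1cc(O)c(C=O)cc1[C@H]1C=C(C)CC[C@@]1(C)/C=C/c1c(OC)ccc(C=O)c1O | intermediate
22 | ethyl (triphenylphosphoranylidene)acetate | CCOC(=O)C=P(c1ccccc1)(c1ccccc1)c1ccccc1 | starting material
23 | bis-(E)-cinnamate: 21 with each CHO replaced by (E)-CH=CH–CO2Et (not isolated) | COc1cc(O)c(/C=C/C(=O)OCC)cc1[C@H]1C=C(C)CC[C@@]1(C)/C=C/c1c(OC)ccc(/C=C/C(=O)OCC)c1O | intermediate
24 | 7-methoxy-6-{(1S,6S)-6-[(E)-2-(7-methoxy-2-oxo-2H-chromen-8-yl)ethenyl]-3,6-dimethylcyclohex-2-en-1-yl}-2H-chromen-2-one | COc1cc2oc(=O)ccc2cc1[C@H]1C=C(C)CC[C@@]1(C)/C=C/c1c(OC)ccc2ccc(=O)oc12 | target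

**Step count and risks**

Total steps: 15. Longest linear sequence: 9 steps (1, 2, 5, 6, 7, 12, 13, 14, 15).

Steps most likely to fail:

1. Step 15. The second annulation may stall: one of the two cinnamates, most likely that of ring B whose phenol is flanked by the styryl group, may lactonise slowly, or phosphine-induced oligomerisation of the cinnamates may compete. The fallback sets out from 21 and uses (triphenylphosphoranylidene)ketene (Ph3P=C=C=O) in toluene at 100 °C. Each phenol adds across the ketene C=C to give the bis[(triphenylphosphoranylidene)acetate] aryl ester F8, which is not isolated. Intramolecular Wittig reaction of each ester ylide with its ortho CHO then closes both pyranones with the ring-enforced cis C3=C4 geometry. The fallback comes back to the route at 24.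

2. Step 12. The hindered, electron-rich carbanion may add slowly to the neopentyl aldehyde, or the sequence may stall at the β-oxido phosphonate before elimination. The fallback sets out from 11. Takai–Utimoto olefination (CrCl2, CHI3, THF, 0 °C → rt) should give the (E)-vinyl iodide 1-{(1S,6R)-6-[(E)-2-iodoethenyl]-3,6-dimethylcyclohex-2-en-1-yl}-2-methoxy-4-(methoxymethoxy)benzene F5. In parallel, commercial 3-methoxyphenol is protected (MOMCl, i-Pr2NEt) to 1-methoxy-3-(methoxymethoxy)benzene F6. Lithiation of F6 between the two oxygens (n-BuLi, THF, 0 °C) and quenching with 2-isopropoxy-4,4,5,5-tetramethyl-1,3,2-dioxaborolane gives 2-[2-methoxy-6-(methoxymethoxy)phenyl]-4,4,5,5-tetramethyl-1,3,2-dioxaborolane F7. Suzuki–Miyaura coupling of F5 with F7 (Pd(OAc)2, SPhos, K3PO4, THF–H2O, 50 °C) keeps the E geometry and comes back to the route at 18.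

3. Step 7. The aldehyde enolate may be methylated with poor facial selectivity, or O-methylation may compete. The fallback sets out from 9 and uses the bulkier ester enolate, in which allylic strain locks the aryl group axial. Pinnick oxidation (NaClO2, NaH2PO4, 2-methyl-2-butene, t-BuOH–H2O) gives (1S,2S)-2-[2-methoxy-4-(methoxymethoxy)phenyl]-4-methylcyclohex-3-ene-1-carboxylic acid F1. Esterification (MeI, K2CO3, DMF) gives methyl (1S,2S)-2-[2-methoxy-4-(methoxymethoxy)phenyl]-4-methylcyclohex-3-ene-1-carboxylate F2. Enolate methylation (LiN(i-Pr)2, THF, −78 °C, then MeI) should give methyl (1R,2R)-2-[2-methoxy-4-(methoxymethoxy)phenyl]-1,4-dimethylcyclohex-3-ene-1-carboxylate F3. Reduction (LiAlH4, THF, 0 °C) gives {(1R,2S)-2-[2-methoxy-4-(methoxymethoxy)phenyl]-1,4-dimethylcyclohex-3-en-1-yl}methanol F4, and Dess–Martin oxidation (CH2Cl2, rt) comes back to the route at 11.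

**Further compounds**

F1 | step 7 | (1S,2S)-2-[2-methoxy-4-(methoxymethoxy)phenyl]-4-methylcyclohex-3-ene-1-carboxylic acid | COc1cc(OCOC)ccc1[C@H]1C=C(C)CC[C@@H]1C(=O)O
F2 | step 7 | methyl (1S,2S)-2-[2-methoxy-4-(methoxymethoxy)phenyl]-4-methylcyclohex-3-ene-1-carboxylate | COc1cc(OCOC)ccc1[C@H]1C=C(C)CC[C@@H]1C(=O)OC
F3 | step 7 | methyl (1R,2R)-2-[2-methoxy-4-(methoxymethoxy)phenyl]-1,4-dimethylcyclohex-3-ene-1-carboxylate | COc1cc(OCOC)ccc1[C@H]1C=C(C)CC[C@@]1(C)C(=O)OC
F4 | step 7 | {(1R,2S)-2-[2-methoxy-4-(methoxymethoxy)phenyl]-1,4-dimethylcyclohex-3-en-1-yl}methanol | COc1cc(OCOC)ccc1[C@H]1C=C(C)CC[C@@]1(C)CO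
F5 | step 12 | 1-{(1S,6R)-6-[(E)-2-iodoethenyl]-3,6-dimethylcyclohex-2-en-1-yl}-2-methoxy-4-(methoxymethoxy)benzene | COc1cc(OCOC)ccc1[C@H]1C=C(C)CC[C@@]1(C)/C=C/I
F6 | step 12 | 1-methoxy-3-(methoxymethoxy)benzene | COCOc1cccc(OC)c1
F7 | step 12 | 2-[2-methoxy-6-(methoxymethoxy)phenyl]-4,4,5,5-tetramethyl-1,3,2-dioxaborolane | COCOc1cccc(OC)c1B1OC(C)(C)C(C)(C)O1
F8 | step 15 | bis[(triphenylphosphoranylidene)acetate] aryl ester of 21 (both phenolic oxygens acylated; not isolated) | COc1cc(OC(=O)C=P(c2ccccc2)(c2ccccc2)c2ccccc2)c(C=O)cc1[C@H]1C=C(C)CC[C@@]1(C)/C=C/c1c(OC)ccc(C=O)c1OC(=O)C=P(c1ccccc1)(c1ccccc1)c1ccccc1
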